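**Retrosynthetic overview** (labdane-style numbering: decalin C1–C10, gem-dimethyl on C4, methyls on C8 and C10, side chain C11–C16 from C9, butenolide on C16)
- The target is a cis-fused decalin (C10 methyl and C5 hydrogen on the same face; 5R,10S). The butenolide is attached last by a Stille coupling at C16, and the C13=C14 bond comes from a directed aldol condensation of a C13 aldehyde with a C14–C16 stannyl enal.
- Ring B is opened at the tetrasubstituted C8=C9 alkene (McMurry coupling of a C8/C9 diketone). The C8 ketone arises by cross-metathesis of a C6=C7 propenyl group with methyl vinyl ketone, the C9 ketone from a C9 carboxylic acid.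
- The strategy rests on the C5–C10 bond of ring A: quaternary C10 (methyl, C9) joined to tertiary C5 next to the C4 gem-dimethyl carbon, with C9 and C6 cis on ring A. This bond is made by Ireland–Claisen ring contraction of the silyl ketene acetal of a ten-membered (S,Z)-allylic lactone.
- The lactone comes from Yamaguchi closure of a (7Z,9S)-hydroxy acid built from isobutyronitrile, 1-bromo-3-chloropropane, an acetyl Weinreb amide and diethyl methylmalonate; the carbinol is set by Noyori transfer hydrogenation of an ynone.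
- Order of ring formation: ten-membered lactone (step 9), ring A (step 11), ring B (step 16); the butenolide ring is brought in intact (step 22).

Key step: step 11

Assumption: the α-methyl centre of 14–16 is carried as both epimers because enolisation in step 10 erases it, and the (S,S)-TsDPEN ruthenium catalyst is taken to give the (S)-carbinol as is usual for alkynyl methyl ketones (to be confirmed by Mosher ester analysis of 9; the antipodal catalyst would be used otherwise).

**Route**

Step 1
Reactants: 1 isobutyronitrile; 2 1-bromo-3-chloropropane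
Product: 3 5-chloro-2,2-dimethylpentanenitrile
Conditions: LiN(iPr)2, THF, −78 °C; then 2, −78 °C → rt
Reagents that add atoms: none
Why: The α-cyano carbanion is alkylated (SN2) at the bromide end only, because bromide leaves much faster than chloride.

Step 2
Reactants: 3 5-chloro-2,2-dimethylpentanenitrile
Product: 4 5-chloro-2,2-dimethylpentanal
Conditions: i-Bu2AlH, CH2Cl2, −78 °C; then 1 M aq. HCl, 0 °C
Reagents that add atoms: water, O
Why: Partial reduction of a nitrile with i-Bu2AlH stops at the N-aluminio imine, which acid hydrolysis converts to the aldehyde while the alkyl chloride is untouched.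

Step 3
Reactants: 4 5-chloro-2,2-dimethylpentanal; 5 dimethyl (1-diazo-2-oxopropyl)phosphonate
Product: 6 6-chloro-3,3-dimethylhex-1-yne
Conditions: K2CO3, MeOH, 0 °C → rt
Reagents that add atoms: none
Why: Seyferth–Gilbert homologation with the Ohira–Bestmann reagent turns the non-enolisable aldehyde into the terminal alkyne under mild base that leaves the primary chloride alone.

Step 4
Reactants: 6 6-chloro-3,3-dimethylhex-1-yne; 7 N-methoxy-N-methylacetamide
Product: 8 8-chloro-5,5-dimethyloct-3-yn-2-one
Conditions: n-BuLi, THF, −78 °C; then 7, −78 → 0 °C; dilute aq. HCl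
Reagents that add atoms: none
Why: Weinreb ketone synthesis: the lithium acetylide acylates the amide and the chelated tetrahedral adduct prevents a second addition, so the ynone is released on work-up.

Step 5
Reactants: 8 8-chloro-5,5-dimethyloct-3-yn-2-one
Product: 9 (2S)-8-chloro-5,5-dimethyloct-3-yn-2-ol
Conditions: Ru[(S,S)-TsDPEN](p-cymene) (1 mol %), i-PrOH, rt
Reagents that add atoms: none
Why: Noyori asymmetric transfer hydrogenation of an alkynyl methyl ketone should set the (S)-carbinol, the alkyne taking the place of the aryl group in the catalyst-controlled hydride delivery.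

Step 6
Reactants: 9 (2S)-8-chloro-5,5-dimethyloct-3-yn-2-ol
Product: 10 (2S,3Z)-8-chloro-5,5-dimethyloct-3-en-2-ol
Conditions: H2 (1 atm), Pd/CaCO3 poisoned with Pb(OAc)2, quinoline, EtOAc, rt
Reagents that add atoms: none
Why: Lindlar semihydrogenation adds hydrogen syn on the poisoned palladium surface and should give the Z alkene without affecting the carbinol centre or the C–Cl bond.

Step 7
Reactants: 10 (2S,3Z)-8-chloro-5,5-dimethyloct-3-en-2-ol; 11 diethyl methylmalonate
Product: 12 diethyl 2-[(5Z,7S)-7-hydroxy-4,4-dimethyloct-5-en-1-yl]-2-methylpropanedioate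
Conditions: NaH, 11 (slight excess over NaH), DMF, 0 °C; then 10, NaI (cat.), 80 °C
Reagents that add atoms: none
Why: Malonic ester alkylation: the soft malonate anion displaces the primary chloride (Finkelstein catalysis by iodide), while the much less acidic alcohol stays un-ionised.

Step 8
Reactants: 12 diethyl 2-[(5Z,7S)-7-hydroxy-4,4-dimethyloct-5-en-1-yl]-2-methylpropanedioate
Product: 14 (7Z,9S)-9-hydroxy-2,6,6-trimethyldec-7-enoic acid (both C2 epimers), via malonic diacid 13 (not isolated)
Conditions: KOH, EtOH/H2O, reflux; aq. HCl to pH 2, 0 °C; then pyridine, 115 °C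
Reagents that add atoms: potassium hydroxide, [K+].[OH-]
Why: Saponification followed by thermal decarboxylation of the malonic acid (malonic ester synthesis) leaves the α-methyl acid under conditions the Z-allylic alcohol tolerates.

Step 9
Reactants: 14 (7Z,9S)-9-hydroxy-2,6,6-trimethyldec-7-enoic acid
Product: 16 (8Z,10S)-3,7,7,10-tetramethyloxacyclodec-8-en-2-one (both C3 epimers), via mixed anhydride 15 (not isolated)
Conditions: 2,4,6-Cl3C6H2COCl, Et3N, THF, rt; then slow addition to DMAP, toluene, 100 °C (about 2 mM)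
Reagents that add atoms: none
Why: Yamaguchi macrolactonisation at high dilution should close the ten-membered ring with retention at the carbinol, helped by the Z alkene and the gem-dimethyl group (Thorpe–Ingold effect).

Step 10
Reactants: 16 (8Z,10S)-3,7,7,10-tetramethyloxacyclodec-8-en-2-one
Product: 17 tert-butyldimethylsilyl ketene acetal of 16 (ring oxygen cis to lactone C4; 8Z,10S)
Conditions: LiN(iPr)2, TBSCl, DMPU, THF, −78 °C → rt (in situ quench); filter under argon, exchange solvent
Reagents that add atoms: tert-butyldimethylsilyl chloride, CC(C)(C)[Si](C)(C)Cl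
Why: Kinetic enolisation and O-silylation (Ireland conditions) give the ketene acetal; both C3 epimers converge, the ring fixes its geometry, and TBS is chosen in place of a smaller silyl group to withstand the heating of step 11.

Step 11
Reactants: 17 tert-butyldimethylsilyl ketene acetal of 16
Product: 19 (1S,2R)-1,3,3-trimethyl-2-[(E)-prop-1-en-1-yl]cyclohexane-1-carboxylic acid, via silyl ester 18 (not isolated)
Conditions: toluene, 110 °C (xylene, 140 °C if slow); then 1 M aq. HCl, THF, rt
Reagents that add atoms: none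
Why: The ketene acetal undergoes a concerted suprafacial [3,3]-sigmatropic shift (Ireland–Claisen rearrangement) in which lactone C3 bonds to alkene carbon C8 (the future C10–C5 bond) while the allylic C–O bond breaks, driven by the new silyl ester C=O bond and the release of medium-ring strain. The closest known reaction type is the Ireland–Claisen ring contraction of macrocyclic allylic lactones to cis-2-alkenylcycloalkanecarboxylic acids. Ring A closes transannularly: the new σ bond spans the ten-membered ring, so the two bonding carbons and the four-carbon tether between them (future C1–C4) become the cyclohexane, a ten-to-six ring contraction. C5 is set by chirality transfer from the (S)-carbinol: A(1,3) strain with the gem-dimethyl carbon keeps the carbinol hydrogen in the alkene plane, so oxygen departs from one face only, the methyl group sits outside and the propenyl group emerges E. C10 is set by the ring, which holds the ring oxygen cis to C4 in the ketene acetal and the alkene Z, so only a boat-like six-atom array is reachable and the carboxyl carbon and the propenyl group end up cis on ring A. The step needs boat over chair and a single alkene face, both secured by the tether and the allylic strain, and it needs the rearrangement to outrun silyl migration, which is why the TBS group is used.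

Step 12
Reactants: 20 2-(3-chloropropyl)-1,3-dioxolane
Product: 21 [3-(1,3-dioxolan-2-yl)propyl]magnesium chloride
Conditions: Mg turnings (activated with 1,2-dibromoethane), THF, 50 °C
Reagents that add atoms: magnesium, [Mg]
Why: Grignard formation by insertion of magnesium into the primary C–Cl bond; the acetal is inert to the organomagnesium.

Step 13
Reactants: 19 (1S,2R)-1,3,3-trimethyl-2-[(E)-prop-1-en-1-yl]cyclohexane-1-carboxylic acid; 21 [3-(1,3-dioxolan-2-yl)propyl]magnesium chloride
Product: 23 4-(1,3-dioxolan-2-yl)-1-{(1S,2R)-1,3,3-trimethyl-2-[(E)-prop-1-en-1-yl]cyclohexyl}butan-1-one, via acid chloride 22 (not isolated)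
Conditions: (COCl)2, DMF (cat.), CH2Cl2, 0 °C → rt; evaporate; then 21, CuI (10 mol %), THF, −30 → 0 °C
Reagents that add atoms: none
Why: Copper-catalysed acylation of a Grignard reagent by the acid chloride, which has no α-hydrogen and so cannot form a ketene or epimerise, should stop at the hindered C9 ketone.

Step 14
Reactants: 23 ketone from step 13; 24 methyl vinyl ketone (but-3-en-2-one)
Product: 25 (3E)-4-{(1R,2S)-2-[4-(1,3-dioxolan-2-yl)butanoyl]-2,6,6-trimethylcyclohexyl}but-3-en-2-one
Conditions: RuCl2(H2IMes)(=CH-C6H4-2-OiPr) (second-generation Hoveyda–Grubbs catalyst, 10 mol %), 24 (10 equiv), toluene, 80 °C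
Reagents that add atoms: none
Why: Olefin cross-metathesis between the electron-rich propenyl group (type 1) and the electron-poor vinyl ketone (type 2) should give the enone with loss of propene under neutral conditions that cannot epimerise C5.

Step 15
Reactants: 25 enone from step 14
Product: 26 4-(1,3-dioxolan-2-yl)-1-[(1S,2R)-1,3,3-trimethyl-2-(3-oxobutyl)cyclohexyl]butan-1-one
Conditions: H2 (1 atm), Pd/C, EtOAc, rt
Reagents that add atoms: none
Why: Catalytic hydrogenation saturates the conjugated C6=C7 bond and leaves both ketones and the acetal intact.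

Step 16
Reactants: 26 diketone from step 15
Product: 27 2-{3-[(4aR,8aS)-2,5,5,8a-tetramethyl-3,4,4a,5,6,7,8,8a-octahydronaphthalen-1-yl]propyl}-1,3-dioxolane
Conditions: TiCl3(DME)1.5, Zn(Cu), DME, reflux; syringe-pump addition of 26
Reagents that add atoms: none
Why: Intramolecular McMurry coupling of the 1,6-diketone by low-valent titanium forms the pinacolate and deoxygenates it to the tetrasubstituted C8=C9 alkene, closing ring B on the preset cis C5/C10 pair.

Step 17
Reactants: 27 decalin acetal from step 16
Product: 28 4-[(4aR,8aS)-2,5,5,8a-tetramethyl-3,4,4a,5,6,7,8,8a-octahydronaphthalen-1-yl]butanal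
Conditions: PPTS, acetone/H2O, 50 °C
Reagents that add atoms: water, O
Why: Mild acid-catalysed acetal hydrolysis frees the aldehyde without isomerising the tetrasubstituted alkene.

Step 18
Reactants: 29 prop-2-yn-1-ol; 30 tributyltin hydride
Product: 31 (2E)-3-(tributylstannyl)prop-2-en-1-ol
Conditions: 30 (1.3 equiv), AIBN (cat.), neat, 80 °C; chromatography
Reagents that add atoms: none
Why: Radical hydrostannation of the terminal alkyne with excess stannane under equilibrating conditions should give mainly the (E)-β-stannyl allylic alcohol, separable from its isomers.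

Step 19
Reactants: 31 (2E)-3-(tributylstannyl)prop-2-en-1-ol
Product: 32 (2E)-3-(tributylstannyl)prop-2-enal
Conditions: MnO2, CH2Cl2, rt
Reagents that add atoms: none
Why: MnO2 oxidises the allylic alcohol selectively to the enal without cleaving the vinyl C–Sn bond.

Step 20
Reactants: 28 aldehyde from step 17; 32 (2E)-3-(tributylstannyl)prop-2-enal
Product: 35 (2E,4E)-2-{2-[(4aR,8aS)-2,5,5,8a-tetramethyl-3,4,4a,5,6,7,8,8a-octahydronaphthalen-1-yl]ethyl}-5-(tributylstannyl)penta-2,4-dienal, via N-tert-butyl imine 33 (not isolated), via hydroxy imine aldol adduct 34 (not isolated)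
Conditions: t-BuNH2, 4 Å MS, Et2O, rt; evaporate; LiN(iPr)2, THF, −78 °C; then 32, −78 °C; then AcOH/NaOAc buffer, THF/H2O, rt
Reagents that add atoms: water, O
Why: Wittig directed aldol condensation: the lithiated imine adds 1,2 to the non-enolisable enal, and buffered hydrolysis with dehydration should give the 2-alkyl dienal as the thermodynamically preferred E isomer (formyl group trans to C15).

Step 21
Reactants: 35 dienal from step 20
Product: 36 (2E,4E)-2-{2-[(4aR,8aS)-2,5,5,8a-tetramethyl-3,4,4a,5,6,7,8,8a-octahydronaphthalen-1-yl]ethyl}-5-(tributylstannyl)penta-2,4-dien-1-ol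
Conditions: NaBH4, CeCl3·7H2O, MeOH, −40 °C
Reagents that add atoms: none
Why: Luche reduction takes the aldehyde 1,2 to the primary allylic alcohol and leaves the diene and the stannane untouched.

Step 22
Reactants: 36 dienol from step 21; 37 4-bromofuran-2(5H)-one
Product: 38 4-[(1E,3E)-4-(hydroxymethyl)-6-[(4aR,8aS)-2,5,5,8a-tetramethyl-3,4,4a,5,6,7,8,8a-octahydronaphthalen-1-yl]hexa-1,3-dien-1-yl]furan-2(5H)-one (CNP0232848.3)
Conditions: Pd2(dba)3 (2.5 mol %), AsPh3, CuI, NMP, rt → 45 °C
Reagents that add atoms: none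
Why: Stille coupling of the (E)-dienylstannane with the vinylogous acyl bromide proceeds with retention of both alkene geometries under neutral conditions that the butenolide and the free alcohol tolerate.

**Compound list**
1 | isobutyronitrile | CC(C)C#N | starting material
2 | 1-bromo-3-chloropropane | ClCCCBr | starting material
3 | 5-chloro-2,2-dimethylpentanenitrile | CC(C)(CCCCl)C#N | intermediate
4 | 5-chloro-2,2-dimethylpentanal | CC(C)(CCCCl)C=O | intermediate
5 | dimethyl (1-diazo-2-oxopropyl)phosphonate | COP(=O)(OC)C(=[N+]=[N-])C(C)=O | starting material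
6 | 6-chloro-3,3-dimethylhex-1-yne | C#CC(C)(C)CCCCl | intermediate
7 | N-methoxy-N-methylacetamide | CON(C)C(C)=O | starting material
8 | 8-chloro-5,5-dimethyloct-3-yn-2-one | CC(=O)C#CC(C)(C)CCCCl | intermediate
9 | (2S)-8-chloro-5,5-dimethyloct-3-yn-2-ol | C[C@H](O)C#CC(C)(C)CCCCl | intermediate
10 | (2S,3Z)-8-chloro-5,5-dimethyloct-3-en-2-ol | C[C@H](O)/C=C\C(C)(C)CCCCl | intermediate
11 | diethyl methylmalonate | CCOC(=O)C(C)C(=O)OCC | starting material
12 | diethyl 2-[(5Z,7S)-7-hydroxy-4,4-dimethyloct-5-en-1-yl]-2-methylpropanedioate | CCOC(=O)C(C)(CCCC(C)(C)/C=C\[C@H](C)O)C(=O)OCC | intermediate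
13 | 2-[(5Z,7S)-7-hydroxy-4,4-dimethyloct-5-en-1-yl]-2-methylpropanedioic acid (not isolated) | OC(=O)C(C)(CCCC(C)(C)/C=C\[C@H](C)O)C(=O)O | intermediate
14 | (7Z,9S)-9-hydroxy-2,6,6-trimethyldec-7-enoic acid (both C2 epimers) | CC(CCCC(C)(C)/C=C\[C@H](C)O)C(=O)O | intermediate
15 | mixed anhydride of 14 with 2,4,6-trichlorobenzoic acid (not isolated) | CC(CCCC(C)(C)/C=C\[C@H](C)O)C(=O)OC(=O)c1c(Cl)cc(Cl)cc1Cl | intermediate
16 | (8Z,10S)-3,7,7,10-tetramethyloxacyclodec-8-en-2-one (both C3 epimers) | C[C@H]1/C=C\C(C)(C)CCCC(C)C(=O)O1 | intermediate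
17 | tert-butyldimethylsilyl ketene acetal of 16, ring oxygen cis to C4 (8Z,10S) | C[C@H]1/C=C\C(C)(C)CCC/C(C)=C(O[Si](C)(C)C(C)(C)C)\O1 | intermediate
18 | tert-butyldimethylsilyl (1S,2R)-1,3,3-trimethyl-2-[(E)-prop-1-en-1-yl]cyclohexane-1-carboxylate (not isolated) | CC(C)(C)[Si](C)(C)OC(=O)[C@@]1(C)CCCC(C)(C)[C@H]1/C=C/C | intermediate
19 | (1S,2R)-1,3,3-trimethyl-2-[(E)-prop-1-en-1-yl]cyclohexane-1-carboxylic acid | OC(=O)[C@@]1(C)CCCC(C)(C)[C@H]1/C=C/C | intermediate
20 | 2-(3-chloropropyl)-1,3-dioxolane | ClCCCC1OCCO1 | starting material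
21 | [3-(1,3-dioxolan-2-yl)propyl]magnesium chloride | Cl[Mg]CCCC1OCCO1 | intermediate
22 | (1S,2R)-1,3,3-trimethyl-2-[(E)-prop-1-en-1-yl]cyclohexane-1-carbonyl chloride (not isolated) | ClC(=O)[C@@]1(C)CCCC(C)(C)[C@H]1/C=C/C | intermediate
23 | 4-(1,3-dioxolan-2-yl)-1-{(1S,2R)-1,3,3-trimethyl-2-[(E)-prop-1-en-1-yl]cyclohexyl}butan-1-one | O=C(CCCC1OCCO1)[C@@]2(C)CCCC(C)(C)[C@H]2/C=C/C | intermediate
24 | methyl vinyl ketone | CC(=O)C=C | starting material
25 | (3E)-4-{(1R,2S)-2-[4-(1,3-dioxolan-2-yl)butanoyl]-2,6,6-trimethylcyclohexyl}but-3-en-2-one | O=C(CCCC1OCCO1)[C@@]2(C)CCCC(C)(C)[C@H]2/C=C/C(C)=O | intermediate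
26 | 4-(1,3-dioxolan-2-yl)-1-[(1S,2R)-1,3,3-trimethyl-2-(3-oxobutyl)cyclohexyl]butan-1-one | O=C(CCCC1OCCO1)[C@@]2(C)CCCC(C)(C)[C@H]2CCC(C)=O | intermediate
27 | 2-{3-[(4aR,8aS)-2,5,5,8a-tetramethyl-3,4,4a,5,6,7,8,8a-octahydronaphthalen-1-yl]propyl}-1,3-dioxolane | CC1=C(CCCC2OCCO2)[C@@]3(C)CCCC(C)(C)[C@H]3CC1 | intermediate
28 | 4-[(4aR,8aS)-2,5,5,8a-tetramethyl-3,4,4a,5,6,7,8,8a-octahydronaphthalen-1-yl]butanal | CC1=C(CCCC=O)[C@@]2(C)CCCC(C)(C)[C@H]2CC1 | intermediate
29 | prop-2-yn-1-ol | C#CCO | starting material
30 | tributyltin hydride | CCCC[SnH](CCCC)CCCC | starting material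
31 | (2E)-3-(tributylstannyl)prop-2-en-1-ol | CCCC[Sn](CCCC)(CCCC)/C=C/CO | intermediate
32 | (2E)-3-(tributylstannyl)prop-2-enal | CCCC[Sn](CCCC)(CCCC)/C=C/C=O | intermediate
33 | N-tert-butyl imine of 28 (not isolated) | CC1=C(CCCC=NC(C)(C)C)[C@@]2(C)CCCC(C)(C)[C@H]2CC1 | intermediate
34 | β-hydroxy imine aldol adduct of 33 and 32, mixture of diastereomers at the two new centres (not isolated) | CC1=C(CCC(C=NC(C)(C)C)C(O)/C=C/[Sn](CCCC)(CCCC)CCCC)[C@@]2(C)CCCC(C)(C)[C@H]2CC1 | intermediate
35 | (2E,4E)-2-{2-[(4aR,8aS)-2,5,5,8a-tetramethyl-3,4,4a,5,6,7,8,8a-octahydronaphthalen-1-yl]ethyl}-5-(tributylstannyl)penta-2,4-dienal | CC1=C(CC/C(C=O)=C\C=C\[Sn](CCCC)(CCCC)CCCC)[C@@]2(C)CCCC(C)(C)[C@H]2CC1 | intermediate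
36 | (2E,4E)-2-{2-[(4aR,8aS)-2,5,5,8a-tetramethyl-3,4,4a,5,6,7,8,8a-octahydronaphthalen-1-yl]ethyl}-5-(tributylstannyl)penta-2,4-dien-1-ol | CC1=C(CC/C(CO)=C\C=C\[Sn](CCCC)(CCCC)CCCC)[C@@]2(C)CCCC(C)(C)[C@H]2CC1 | intermediate
37 | 4-bromofuran-2(5H)-one | BrC1=CC(=O)OC1 | starting material
38 | 4-[(1E,3E)-4-(hydroxymethyl)-6-[(4aR,8aS)-2,5,5,8a-tetramethyl-3,4,4a,5,6,7,8,8a-octahydronaphthalen-1-yl]hexa-1,3-dien-1-yl]furan-2(5H)-one | CC1=C(CC/C(=C\C=C\C2=CC(=O)OC2)CO)[C@@]2(C)CCCC(C)(C)[C@H]2CC1 | target

**Step count**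
Total: 22 steps. Longest linear sequence: 19 steps (steps 1–11, 13–17, 20–22); steps 12, 18 and 19 prepare side reagents.

**Steps most likely to fail**

1. Step 11. On heating, the tetrasubstituted silyl ketene acetal may undergo oxygen-to-carbon silyl migration or fragment before the crowded boat transition state is reached, so that the C5–C10 bond does not form. The fallback sets out from 10 and comes back at 19; it leaves the C10 methyl group out of the rearrangement and adds it afterwards. Sodium diethyl malonate (excess; NaH, NaI, DMF, 80 °C) would be alkylated with 10 to give diethyl 2-[(5Z,7S)-7-hydroxy-4,4-dimethyloct-5-en-1-yl]propanedioate F1. KOH and then acid would give the malonic diacid F2, and hot pyridine would decarboxylate it to (7Z,9S)-9-hydroxy-6,6-dimethyldec-7-enoic acid F3. Yamaguchi conditions would take this through the mixed 2,4,6-trichlorobenzoic anhydride F4 to (8Z,10S)-7,7,10-trimethyloxacyclodec-8-en-2-one F5. LiN(iPr)2/TBSCl would give the trisubstituted silyl ketene acetal F6, which should rearrange through the same boat at lower temperature to the silyl ester F7 and, after hydrolysis, to the cis acid (1S,2S)-3,3-dimethyl-2-[(E)-prop-1-en-1-yl]cyclohexane-1-carboxylic acid F8. The dianion of F8 (2.2 equiv LiN(iPr)2, THF, 0 °C) would then be methylated with MeI on the face opposite the neighbouring propenyl group, which A(1,3) strain holds axial, to give 19.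

2. Step 14. Initiation on the propenyl alkene, which is flanked by two quaternary carbons, may be too slow, so that the catalyst is consumed by dimerising the vinyl ketone. The fallback sets out from 23 and comes back at 25. Lemieux–Johnson cleavage of the propenyl group (OsO4 cat., NaIO4, 2,6-lutidine, dioxane/H2O) would give (1R,2S)-2-[4-(1,3-dioxolan-2-yl)butanoyl]-2,6,6-trimethylcyclohexane-1-carbaldehyde F9. Wittig olefination with the neutral stabilised ylide 1-(triphenylphosphoranylidene)propan-2-one (toluene, 90 °C), which is not basic enough to epimerise C5 or enolise the ketone, would then give 25.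

3. Step 16. The hindered C9 ketone may simply be reduced to the alcohol, or the coupling may stop at the titanium pinacolate and give the diol instead of the alkene. The fallback sets out from 26 and comes back at 27. Double methylenation with Cp2TiMe2 (toluene, 80 °C) would give the diene 2-{4-[(1S,2R)-1,3,3-trimethyl-2-(3-methylbut-3-en-1-yl)cyclohexyl]pent-4-en-1-yl}-1,3-dioxolane F10. Ring-closing metathesis of its two 1,1-disubstituted alkenes with RuCl2[1,3-bis(2-methylphenyl)imidazolidin-2-ylidene](=CH-C6H4-2-OiPr) (benzene, 60 °C) would close ring B at C8=C9 with loss of ethene and give 27.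

Further compounds
F1 | step 11 | diethyl 2-[(5Z,7S)-7-hydroxy-4,4-dimethyloct-5-en-1-yl]propanedioate | CCOC(=O)C(CCCC(C)(C)/C=C\[C@H](C)O)C(=O)OCC
F2 | step 11 | 2-[(5Z,7S)-7-hydroxy-4,4-dimethyloct-5-en-1-yl]propanedioic acid | OC(=O)C(CCCC(C)(C)/C=C\[C@H](C)O)C(=O)O
F3 | step 11 | (7Z,9S)-9-hydroxy-6,6-dimethyldec-7-enoic acid | OC(=O)CCCCC(C)(C)/C=C\[C@H](C)O
F4 | step 11 | mixed anhydride of F3 with 2,4,6-trichlorobenzoic acid | O=C(CCCCC(C)(C)/C=C\[C@H](C)O)OC(=O)c1c(Cl)cc(Cl)cc1Cl
F5 | step 11 | (8Z,10S)-7,7,10-trimethyloxacyclodec-8-en-2-one | C[C@H]1/C=C\C(C)(C)CCCCC(=O)O1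
F6 | step 11 | tert-butyldimethylsilyl ketene acetal of F5 | C[C@H]1/C=C\C(C)(C)CCC/C=C(O[Si](C)(C)C(C)(C)C)\O1
F7 | step 11 | tert-butyldimethylsilyl (1S,2S)-3,3-dimethyl-2-[(E)-prop-1-en-1-yl]cyclohexane-1-carboxylate | CC(C)(C)[Si](C)(C)OC(=O)[C@H]1CCCC(C)(C)[C@H]1/C=C/C
F8 | step 11 | (1S,2S)-3,3-dimethyl-2-[(E)-prop-1-en-1-yl]cyclohexane-1-carboxylic acid | OC(=O)[C@H]1CCCC(C)(C)[C@H]1/C=C/C
F9 | step 14 | (1R,2S)-2-[4-(1,3-dioxolan-2-yl)butanoyl]-2,6,6-trimethylcyclohexane-1-carbaldehyde | O=C(CCCC1OCCO1)[C@@]2(C)CCCC(C)(C)[C@H]2C=O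
F10 | step 16 | 2-{4-[(1S,2R)-1,3,3-trimethyl-2-(3-methylbut-3-en-1-yl)cyclohexyl]pent-4-en-1-yl}-1,3-dioxolane | C=C(CCCC1OCCO1)[C@@]2(C)CCCC(C)(C)[C@H]2CCC(C)=C
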